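The constants used here are those of an exercise; what happens was integrated by code.

The neighbouring flasks share their free base and protonated nucleophile and differ in the solid electrophile charged, so the row tells what extra solid buys.

| setting | south-west | east | south-east | south |
|---|---|---|---|---|
| solid electrophile | 0.12 M | 0.20 M | 0.30 M | 0.50 M |
| free base | 0.220 M | 0.220 M | 0.220 M | 0.220 M |
| protonated nucleophile | 0.400 M | 0.400 M | 0.400 M | 0.400 M |
| time | 5.0 d | 5.0 d | 5.0 d | 5.0 d |

    electrophile + nucleophile → acid set free + target (k1 = 2.2 L mol⁻¹ h⁻¹)
    acid set free + free base ⇌ salt of the base, settled at all times (K2 = 40000 L mol⁻¹)
    solid electrophile ⇌ electrophile, rate k3*(cs3 - [electrophile]) while solid is left; crystals form when [electrophile] > cs3 (cs3 = 0.084 M, k3 = 0.031 h⁻¹)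
    nucleophile + acid set free ⇌ protonated nucleophile, settled at all times (K4 = 35000 L mol⁻¹)

- as a solid, counted per litre of solution: solid electrophile
- at the start none of the solid electrophile is in solution
- a step back or a flat step of under half a percent of the largest counts as no turn
- "hardly changes" means that all values lie within two and a half points (for a concentration: within two and a half percent of the largest)
- a step back or a flat step of under half a percent of the largest counts as no turn
- run time (south-west): 5.0 d

- [target] at the end for south-west, east, south-east, south, in this order
- the course of these numbers from the first flask to the last (rises all the way / rises, then falls / hardly changes / falls, then rises / falls all the way)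

I draw c(target) for south-west first. Free base and nucleophile compete for the proton almost evenly, their constants standing in the ratio 1.14, and solving that balance puts c(nucleophile) at the start at 0.146 M. Dissolved electrophile then lasts about 3.11 h, which is shorter than the 32.3 h of dissolving, so at the start dissolving is the rate-limiting step and the curve starts straight with a slope near 0.002604 M h⁻¹.

Each target uses one nucleophile, and its acid takes one more base, so as long as the acid stays bound, the sum of free base and nucleophile falls by two per target. It starts at 0.220 M, so it nears zero at a target of 0.110 M, which I call the knee level. The straight line gets there after 1.76 d, and I expect the real knee somewhat later.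

Past the knee I expect acid to stand free, two for each target above the knee level, holding c(nucleophile) down, so the curve turns into a creep whose speed goes with the electrophile in solution. I therefore carry one quantity, the surplus: the electrophile I expect in solution past the knee, taken as the smaller of the charge minus the knee level and the solubility. It is 0.0100 M in south-west, but 0.0840 M in east and the same 0.0840 M in south. If c(electrophile) stands at the surplus throughout the creep, the square of the excess over the knee level grows steadily, which gives 0.00376 M for south-west and 0.0109 M for each of the others. I commit to 0.114 M for south-west and 0.121 M for east, south-east and south: a rise, then a level, and since a flat step counts as no turn, that is a row that rises all the way.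

The forecast gives 0.109 M, 0.11 M, 0.11 M, 0.11 M and hardly changes, holding that “extra solid adds nothing”, where my row rises.

The flasks give 0.110 M, 0.116 M, 0.116 M, 0.116 M, and the course rises all the way. My numbers stand higher by 0.00376 M in south-west and 0.00490 M in east. South-west holds 0.0103 M of electrophile at 5.00 d against its surplus of 0.0100 M. In east, at 5.00 d, solid stands at 6.97 % of its charge, and the electrophile in solution is 0.0705 M, below its surplus of 0.0840 M.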